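## Retrosynthetic overview

1. The target is disconnected at C5–C10: an acid-triggered transannular cation–olefin closure of a (1(10)E,4E)-germacra-1(10),4,11(13)-trien-12-oate that already carries the 3-propanoate, the 8-acetate and the methyl acrylate forms both six-membered rings last and sets C10.
2. The germacratriene is disconnected at C7–C8: intramolecular zinc Barbier allylation of an acyclic ω-formyl (Z)-2-(bromomethyl)enoate closes the ten-membered ring and sets C7 and C8 (cis).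
3. The bromomethyl enoate comes from cross-metathesis (C7=C11) with methyl 2-(bromomethyl)acrylate, after Stille vinylation (C6–C7) of an allylic acetate.
4. The C3 carbinol comes from α-selective allylbarium addition (C2–C3) of an (E)-allylic chloride (Negishi carboalumination of a butynyl silyl ether) to (E)-4-acetoxy-2-methylbut-2-enal; Sharpless kinetic resolution gives 3S.
5. Ring order: the ten-membered carbocycle first (step 10), then ring A and ring B of the decalin in one transannular event (step 11).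

Assumption: locants C1–C15 follow eudesmane/germacrane numbering (C3 propanoate, C7 acrylate, C8 acetate, C10 angular methyl); TBS = tert-butyldimethylsilyl, TBDPS = tert-butyldiphenylsilyl; compounds 1, 6 and 13 are taken as catalogue chemicals.

## Route

Step 1
Reactants: 1 tert-butyl(but-3-yn-1-yloxy)dimethylsilane
Product: 4 (2E)-5-(TBS-oxy)-3-methylpent-2-en-1-ol, via alkenylalane 2 (not isolated), via lithium alkenylalanate 3 (not isolated)
Conditions: Me3Al, Cp2ZrCl2 (0.25 equiv), CH2Cl2, 0→23 °C; n-BuLi, THF, −78 °C; (CH2O)n, −78→23 °C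
Reagents that add atoms: trimethylaluminium C[Al](C)C; paraformaldehyde (as formaldehyde) C=O
Why: Zirconium-catalysed Negishi carboalumination adds Me–Al syn across the terminal alkyne with methyl on the internal carbon, and the derived alanate attacks formaldehyde with retention, fixing the E trisubstituted alkene that becomes C1=C10.

Step 2
Reactants: 4 (2E)-5-(TBS-oxy)-3-methylpent-2-en-1-ol
Product: 5 tert-butyl{[(3E)-5-chloro-3-methylpent-3-en-1-yl]oxy}dimethylsilane
Conditions: NCS, Me2S, CH2Cl2, −30→0 °C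
Reagents that add atoms: N-chlorosuccinimide ClN1C(=O)CCC1=O
Why: Corey–Kim chlorination displaces the alkoxysulfonium by SN2 at the primary allylic carbon, without allylic transposition or loss of the E geometry, and leaves the silyl ether alone.

Step 3
Reactants: 5 tert-butyl{[(3E)-5-chloro-3-methylpent-3-en-1-yl]oxy}dimethylsilane; 6 (2E)-3-methyl-4-oxobut-2-en-1-yl acetate
Product: 8 rac-(2E,6E)-9-(TBS-oxy)-4-hydroxy-3,7-dimethylnona-2,6-dien-1-yl acetate, via allylbarium chloride 7 (not isolated)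
Conditions: BaI2, Li, biphenyl, THF, 23 °C; 5, −78 °C; then 6, −78 °C; aq. NH4Cl
Reagents that add atoms: none
Why: Yamamoto allylbarium addition: the γ,γ-disubstituted allylbarium formed at −78 °C reacts at its unsubstituted α-carbon with retention of the E alkene and adds 1,2 to the enal, giving the linear homoallylic carbinol (C2–C3 bond), racemic at C3.

Step 4
Reactants: 8 rac-(2E,6E)-9-(TBS-oxy)-4-hydroxy-3,7-dimethylnona-2,6-dien-1-yl acetate
Product: 9 (2E,4S,6E)-9-(TBS-oxy)-4-hydroxy-3,7-dimethylnona-2,6-dien-1-yl acetate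
Conditions: Ti(OiPr)4 (0.2 equiv), D-(−)-DIPT (0.24 equiv), t-BuOOH (0.6 equiv), 4 Å MS, CH2Cl2, −20 °C, stopped at ca. 55% conversion
Reagents that add atoms: none
Why: Sharpless kinetic resolution: the titanium–D-(−)-tartrate catalyst epoxidises the (R)-allylic alcohol much faster, so the unreacted alcohol is recovered as the (S)-enantiomer, which is the C3 configuration of the target.

Step 5
Reactants: 9 (2E,4S,6E)-9-(TBS-oxy)-4-hydroxy-3,7-dimethylnona-2,6-dien-1-yl acetate
Product: 10 (4E,6S,8E)-11-(TBS-oxy)-5,9-dimethylundeca-1,4,8-trien-6-ol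
Conditions: CH2=CHSnBu3, Pd2(dba)3 (2.5 mol%), LiCl, DMF, 23→40 °C
Reagents that add atoms: tributyl(vinyl)stannane C=C[Sn](CCCC)(CCCC)CCCC
Why: Stille-type coupling of an allylic acetate: zerovalent palladium ionises the primary acetate and the vinyl group is delivered to the unhindered terminus with retention of the E alkene, the free secondary alcohol and the C3 stereocentre being untouched.

Step 6
Reactants: 10 (4E,6S,8E)-11-(TBS-oxy)-5,9-dimethylundeca-1,4,8-trien-6-ol
Product: 11 (4E,6S,8E)-11-(TBS-oxy)-5,9-dimethylundeca-1,4,8-trien-6-yl propanoate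
Conditions: (EtCO)2O, Et3N, DMAP (cat.), CH2Cl2, 0→23 °C
Reagents that add atoms: propanoic anhydride CCC(=O)OC(=O)CC
Why: DMAP-catalysed acylation of the secondary allylic alcohol proceeds with retention at C3 and installs the propanoate of the target early.

Step 7
Reactants: 11 (4E,6S,8E)-11-(TBS-oxy)-5,9-dimethylundeca-1,4,8-trien-6-yl propanoate
Product: 12 (4E,6S,8E)-11-hydroxy-5,9-dimethylundeca-1,4,8-trien-6-yl propanoate
Conditions: HF·pyridine, pyridine, THF, 0→23 °C
Reagents that add atoms: none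
Why: Buffered fluoride desilylation cleaves the primary silyl ether and leaves the allylic propanoate and the skipped diene intact.

Step 8
Reactants: 12 (4E,6S,8E)-11-hydroxy-5,9-dimethylundeca-1,4,8-trien-6-yl propanoate; 13 methyl 2-(bromomethyl)prop-2-enoate
Product: 14 methyl (2Z,5E,7S,9E)-2-(bromomethyl)-12-hydroxy-6,10-dimethyl-7-(propanoyloxy)dodeca-2,5,9-trienoate
Conditions: 13 (4 equiv), second-generation Hoveyda–Grubbs catalyst [1,3-bis(2,4,6-trimethylphenyl)imidazolidin-2-ylidene]dichloro(2-isopropoxybenzylidene)ruthenium (5 mol%), CH2Cl2, 40 °C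
Reagents that add atoms: none
Why: Olefin cross-metathesis: only the monosubstituted terminal alkene of 12 engages the ruthenium carbene and pairs with the non-dimerising 1,1-disubstituted acrylate 13, the preferred geometry placing the chain trans to the ester (2Z), while the trisubstituted alkenes are inert.

Step 9
Reactants: 14 methyl (2Z,5E,7S,9E)-2-(bromomethyl)-12-hydroxy-6,10-dimethyl-7-(propanoyloxy)dodeca-2,5,9-trienoate
Product: 15 methyl (2Z,5E,7S,9E)-2-(bromomethyl)-6,10-dimethyl-12-oxo-7-(propanoyloxy)dodeca-2,5,9-trienoate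
Conditions: Dess–Martin periodinane, pyridine, CH2Cl2, 0 °C; crude used at once
Reagents that add atoms: none
Why: Buffered Dess–Martin oxidation gives the β,γ-unsaturated aldehyde without moving the alkene into conjugation, and the allylic bromide and esters are inert to it.

Step 10
Reactants: 15 methyl (2Z,5E,7S,9E)-2-(bromomethyl)-6,10-dimethyl-12-oxo-7-(propanoyloxy)dodeca-2,5,9-trienoate
Product: 18 methyl (3S,7R,8R,1(10)E,4E)-8-acetoxy-3-(propanoyloxy)germacra-1(10),4,11(13)-trien-12-oate, via allylzinc bromide 16 (not isolated), via bromozinc alkoxide 17 (not isolated)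
Conditions: activated Zn dust, THF, 23 °C, syringe-pump addition (final 2 mM); then Ac2O, Et3N, DMAP, 0→23 °C
Reagents that add atoms: acetic anhydride CC(=O)OC(C)=O
Why: Intramolecular zinc Barbier (Reformatsky-type) allylation under high dilution closes the ten-membered germacrane ring at C7–C8 through a chair transition state of the ester-chelated allylzinc that gives the syn (7,8-cis) adduct, the ring forming in the crown conformer that keeps the C3 ester and C7 side chain pseudo-equatorial so that C7 and C8 are both R, and the zinc alkoxide is acetylated before it can lactonise.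

Step 11
Reactants: 18 methyl (3S,7R,8R,1(10)E,4E)-8-acetoxy-3-(propanoyloxy)germacra-1(10),4,11(13)-trien-12-oate
Product: 19 methyl (3S,7R,8R,10R)-8-acetoxy-3-(propanoyloxy)eudesma-4,11(13)-dien-12-oate (3β-propanoyloxy, 8β-acetoxy; the target)
Conditions: TsOH (0.2 equiv), CH2Cl2, 0→23 °C
Reagents that add atoms: none
Why: Germacrene-to-eudesmane cation–olefin cyclisation: acid protonates the 1(10)-alkene at C1 (the 4,5-alkene is deactivated by the allylic ester), C5 captures the C10 cation transannularly in the chair–chair crown conformer with the C3 and C7 substituents equatorial and only the C8 acetate axial, which sets C10 as R with the methyl cis to the C7 side chain, and loss of H5 (with acid equilibration of any 4(15)-isomer) gives the tetrasubstituted 4-ene.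

## Compound list

1 | tert-butyl(but-3-yn-1-yloxy)dimethylsilane | C#CCCO[Si](C)(C)C(C)(C)C | starting material
2 | [(1E)-4-(TBS-oxy)-2-methylbut-1-en-1-yl]dimethylalane | C/C(=C\[Al](C)C)CCO[Si](C)(C)C(C)(C)C | intermediate (not isolated)
3 | lithium butyl[(1E)-4-(TBS-oxy)-2-methylbut-1-en-1-yl]dimethylalanate | [Li+].CCCC[Al-](C)(C)/C=C(\C)CCO[Si](C)(C)C(C)(C)C | intermediate (not isolated)
4 | (2E)-5-(TBS-oxy)-3-methylpent-2-en-1-ol | C/C(=C\CO)CCO[Si](C)(C)C(C)(C)C | intermediate
5 | tert-butyl{[(3E)-5-chloro-3-methylpent-3-en-1-yl]oxy}dimethylsilane | C/C(=C\CCl)CCO[Si](C)(C)C(C)(C)C | intermediate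
6 | (2E)-3-methyl-4-oxobut-2-en-1-yl acetate, i.e. (E)-4-acetoxy-2-methylbut-2-enal | CC(=O)OC/C=C(\C)C=O | starting material
7 | [(2E)-5-(TBS-oxy)-3-methylpent-2-en-1-yl]barium chloride | C/C(=C\C[Ba]Cl)CCO[Si](C)(C)C(C)(C)C | intermediate (not isolated)
8 | rac-(2E,6E)-9-(TBS-oxy)-4-hydroxy-3,7-dimethylnona-2,6-dien-1-yl acetate (racemic at C4 of the chain) | CC(=O)OC/C=C(\C)C(O)C/C=C(\C)CCO[Si](C)(C)C(C)(C)C | intermediate
9 | (2E,4S,6E)-9-(TBS-oxy)-4-hydroxy-3,7-dimethylnona-2,6-dien-1-yl acetate | CC(=O)OC/C=C(\C)[C@@H](O)C/C=C(\C)CCO[Si](C)(C)C(C)(C)C | intermediate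
10 | (4E,6S,8E)-11-(TBS-oxy)-5,9-dimethylundeca-1,4,8-trien-6-ol | C=CC/C=C(\C)[C@@H](O)C/C=C(\C)CCO[Si](C)(C)C(C)(C)C | intermediate
11 | (4E,6S,8E)-11-(TBS-oxy)-5,9-dimethylundeca-1,4,8-trien-6-yl propanoate | C=CC/C=C(\C)[C@@H](OC(=O)CC)C/C=C(\C)CCO[Si](C)(C)C(C)(C)C | intermediate
12 | (4E,6S,8E)-11-hydroxy-5,9-dimethylundeca-1,4,8-trien-6-yl propanoate | C=CC/C=C(\C)[C@@H](OC(=O)CC)C/C=C(\C)CCO | intermediate
13 | methyl 2-(bromomethyl)prop-2-enoate | C=C(CBr)C(=O)OC | starting material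
14 | methyl (2Z,5E,7S,9E)-2-(bromomethyl)-12-hydroxy-6,10-dimethyl-7-(propanoyloxy)dodeca-2,5,9-trienoate | BrC/C(C(=O)OC)=C\C/C=C(\C)[C@@H](OC(=O)CC)C/C=C(\C)CCO | intermediate
15 | methyl (2Z,5E,7S,9E)-2-(bromomethyl)-6,10-dimethyl-12-oxo-7-(propanoyloxy)dodeca-2,5,9-trienoate | BrC/C(C(=O)OC)=C\C/C=C(\C)[C@@H](OC(=O)CC)C/C=C(\C)CC=O | intermediate
16 | methyl (2Z,5E,7S,9E)-2-[(bromozincio)methyl]-6,10-dimethyl-12-oxo-7-(propanoyloxy)dodeca-2,5,9-trienoate | Br[Zn]C/C(C(=O)OC)=C\C/C=C(\C)[C@@H](OC(=O)CC)C/C=C(\C)CC=O | intermediate (not isolated)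
17 | bromozinc alkoxide of methyl (3S,7R,8R,1(10)E,4E)-8-hydroxy-3-(propanoyloxy)germacra-1(10),4,11(13)-trien-12-oate | C=C(C(=O)OC)[C@H]1C/C=C(\C)[C@@H](OC(=O)CC)C/C=C(\C)C[C@H]1O[Zn]Br | intermediate (not isolated)
18 | methyl (3S,7R,8R,1(10)E,4E)-8-acetoxy-3-(propanoyloxy)germacra-1(10),4,11(13)-trien-12-oate, i.e. methyl 2-[(1R,3E,5S,7E,10R)-10-acetoxy-4,8-dimethyl-5-(propanoyloxy)cyclodeca-3,7-dien-1-yl]prop-2-enoate | C=C(C(=O)OC)[C@H]1C/C=C(\C)[C@@H](OC(=O)CC)C/C=C(\C)C[C@H]1OC(C)=O | intermediate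
19 | methyl (3S,7R,8R,10R)-8-acetoxy-3-(propanoyloxy)eudesma-4,11(13)-dien-12-oate, i.e. methyl 2-[(2R,3R,4aR,7S)-3-acetoxy-4a,8-dimethyl-7-(propanoyloxy)-1,2,3,4,4a,5,6,7-octahydronaphthalen-2-yl]prop-2-enoate | C=C(C(=O)OC)[C@H]1CC2=C(C)[C@@H](OC(=O)CC)CC[C@]2(C)C[C@H]1OC(C)=O | target

## Step count and weak points

Total step count: 11. Longest linear sequence: 11 steps (1 to 19); 6 and 13 enter as bought compounds.

The three steps most likely to fail:

**Step 10 (zinc closure of the ten-membered ring).** The ring size, the cis outcome at C7/C8, the facial control from the remote C3 centre and premature lactonisation of the zinc alkoxide are all uncertain.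

**Step 11 (transannular cyclisation with the allylic propanoate in place).** The acid may ionise the allylic ester, the ester carbonyl may trap the C4 cation, and the exocyclic 4(15)-alkene or the C10 epimer may persist. The fallback sets out from 10 and carries C3 as a robust silyl ether instead of the ester:
- TBDPSCl and imidazole give (4E,6S,8E)-6-(TBDPS-oxy)-11-(TBS-oxy)-5,9-dimethylundeca-1,4,8-triene F1.
- HF·pyridine removes only the primary TBS group to give (3E,6S,7E)-6-(TBDPS-oxy)-3,7-dimethylundeca-3,7,10-trien-1-ol F2.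
- Cross-metathesis with 13 gives methyl (2Z,5E,7S,9E)-2-(bromomethyl)-7-(TBDPS-oxy)-12-hydroxy-6,10-dimethyldodeca-2,5,9-trienoate F3.
- Dess–Martin oxidation gives methyl (2Z,5E,7S,9E)-2-(bromomethyl)-7-(TBDPS-oxy)-6,10-dimethyl-12-oxododeca-2,5,9-trienoate F4.
- Zinc closure and acetylation give methyl (3S,7R,8R,1(10)E,4E)-8-acetoxy-3-(TBDPS-oxy)germacra-1(10),4,11(13)-trien-12-oate F5.
- TsOH gives methyl (3S,7R,8R,10R)-8-acetoxy-3-(TBDPS-oxy)eudesma-4,11(13)-dien-12-oate F6.
- Bu4NF/AcOH frees methyl (3S,7R,8R,10R)-8-acetoxy-3-hydroxyeudesma-4,11(13)-dien-12-oate F7.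
- Propanoic anhydride/DMAP then returns to the route at 19.

**Step 8 (cross-metathesis with the electron-poor, 1,1-disubstituted allylic bromide).** The bromide partner may react sluggishly or poison the catalyst, and the skipped diene may isomerise. The fallback sets out from 11 and builds the allylic bromide in two stages. Cross-metathesis with methyl 2-(hydroxymethyl)acrylate (same catalyst) gives methyl (2E,5E,7S,9E)-12-(TBS-oxy)-2-(hydroxymethyl)-6,10-dimethyl-7-(propanoyloxy)dodeca-2,5,9-trienoate F8. CBr4/PPh3 converts it to methyl (2Z,5E,7S,9E)-2-(bromomethyl)-12-(TBS-oxy)-6,10-dimethyl-7-(propanoyloxy)dodeca-2,5,9-trienoate F9. HF·pyridine then returns to the route at 14.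

Further compounds
F1 | step 11 | (4E,6S,8E)-6-(TBDPS-oxy)-11-(TBS-oxy)-5,9-dimethylundeca-1,4,8-triene | C=CC/C=C(\C)[C@@H](O[Si](c1ccccc1)(c1ccccc1)C(C)(C)C)C/C=C(\C)CCO[Si](C)(C)C(C)(C)C
F2 | step 11 | (3E,6S,7E)-6-(TBDPS-oxy)-3,7-dimethylundeca-3,7,10-trien-1-ol | C=CC/C=C(\C)[C@@H](O[Si](c1ccccc1)(c1ccccc1)C(C)(C)C)C/C=C(\C)CCO
F3 | step 11 | methyl (2Z,5E,7S,9E)-2-(bromomethyl)-7-(TBDPS-oxy)-12-hydroxy-6,10-dimethyldodeca-2,5,9-trienoate | BrC/C(C(=O)OC)=C\C/C=C(\C)[C@@H](O[Si](c1ccccc1)(c1ccccc1)C(C)(C)C)C/C=C(\C)CCO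
F4 | step 11 | methyl (2Z,5E,7S,9E)-2-(bromomethyl)-7-(TBDPS-oxy)-6,10-dimethyl-12-oxododeca-2,5,9-trienoate | BrC/C(C(=O)OC)=C\C/C=C(\C)[C@@H](O[Si](c1ccccc1)(c1ccccc1)C(C)(C)C)C/C=C(\C)CC=O
F5 | step 11 | methyl (3S,7R,8R,1(10)E,4E)-8-acetoxy-3-(TBDPS-oxy)germacra-1(10),4,11(13)-trien-12-oate | C=C(C(=O)OC)[C@H]1C/C=C(\C)[C@@H](O[Si](c2ccccc2)(c2ccccc2)C(C)(C)C)C/C=C(\C)C[C@H]1OC(C)=O
F6 | step 11 | methyl (3S,7R,8R,10R)-8-acetoxy-3-(TBDPS-oxy)eudesma-4,11(13)-dien-12-oate | C=C(C(=O)OC)[C@H]1CC2=C(C)[C@@H](O[Si](c3ccccc3)(c3ccccc3)C(C)(C)C)CC[C@]2(C)C[C@H]1OC(C)=O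
F7 | step 11 | methyl (3S,7R,8R,10R)-8-acetoxy-3-hydroxyeudesma-4,11(13)-dien-12-oate | C=C(C(=O)OC)[C@H]1CC2=C(C)[C@@H](O)CC[C@]2(C)C[C@H]1OC(C)=O
F8 | step 8 | methyl (2E,5E,7S,9E)-12-(TBS-oxy)-2-(hydroxymethyl)-6,10-dimethyl-7-(propanoyloxy)dodeca-2,5,9-trienoate | OC/C(C(=O)OC)=C\C/C=C(\C)[C@@H](OC(=O)CC)C/C=C(\C)CCO[Si](C)(C)C(C)(C)C
F9 | step 8 | methyl (2Z,5E,7S,9E)-2-(bromomethyl)-12-(TBS-oxy)-6,10-dimethyl-7-(propanoyloxy)dodeca-2,5,9-trienoate | BrC/C(C(=O)OC)=C\C/C=C(\C)[C@@H](OC(=O)CC)C/C=C(\C)CCO[Si](C)(C)C(C)(C)C
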